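## Analysis of the target

Vitisinol B is built on a dibenzo-fused cycloheptane. The seven-membered carbocycle runs through Ca (the CH carrying ring E, the 5-formyl-2-hydroxyphenyl group), two adjacent carbons of ring A (C4 and C3a), C3, two adjacent carbons of ring B (B1 and B6) and Cc (the CH carrying a 4-hydroxyphenyl group). Ring A is also fused through C3a and C7a to a 2,3-dihydrofuran: C3 is shared with the seven-membered ring and C2 is an O–CH bearing the second 4-hydroxyphenyl group. Ring A has its free hydroxyl on C6, and ring B is a resorcinol with oxygen on B3 and B5 (B5 next to B6, B4 between them). All four stereocentres are benzylic methines: C2 (S) and C3 (S) are trans on the dihydrofuran; on the seven-membered ring the hydrogens on Ca (R) and C3 are cis to each other and trans to the hydrogen on Cc (S), so ring E and the Cc aryl group are trans. The sensitive features are six free phenols, an aryl aldehyde para to a phenol, and the C2–O bond, a 4-oxybenzylic ether that ionises easily under acid. The difficulty is that no stereocentre keeps a functional group beside it, that Ca and Cc are all-carbon centres between three aryl groups, and that the seven-membered ring must be closed between hindered benzylic carbons. The strategy rests on ring B: a 3,5-dioxygenated benzene whose adjacent carbons B1 and B6 carry C3 and Cc is exactly what a 4-methoxy-2-pyrone bound to C3 through its carbon 6, and an alkyne on Cc, give on cycloaddition and decarboxylation. Ring B and the seven-membered ring can therefore be formed together in a step that creates no stereocentre.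

## Retrosynthetic reasoning

**35 to 34 to 32 (unmasking).** No skeletal bond is cut. Target 35 is taken back to its pentamethyl ether 34, and 34 to the aryl boronate 32, in which the B5 oxygen is still a C–B bond and the aldehyde is an acetal. This keeps every late intermediate non-phenolic and keeps the aldehyde masked while the C–B bond is oxidised (through 33). The forward steps must cleave five aryl methyl ethers without ionising the C2–O bond.

**32 to 30 (key disconnection).** Ring B is cut at B1–B6 and B4–B5, with a lactone bridge put back between B1 and B4 (31). These are the only two bonds whose cleavage opens both ring B and the seven-membered ring. The precursor 30 carries a 4-methoxy-2-pyrone on C3 and an alkynyl boronate on Cc, and these map atom for atom onto the 3,5-dioxygenation of ring B. The forward reaction must bend the alkyne over the pyrone within a five-atom tether, but it is thermal and neutral and forms no stereocentre, so all stereochemical work can be finished beforehand.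

**30 to 29 to 24 + 25 (boron and pyrone).** The C–B bond of 30 is cut to the terminal alkyne 29, because an alkynyl boronate would not survive pyrone construction. The pyrone of 29 is cut between its carbons 5 and 6 and at the lactone C–O bond (through 28, 27 and 26), giving the carboxylic acid 24 and the four-carbon bis-silyl dienolate 25. The cut is placed there because a carboxyl carbon on C3 is what the dihydrofuran-forming step delivers. The forward acylation must avoid basic enolates, since C3–H is acidic and lies β to the ring oxygen.

**24 to 20 (alkyne).** The terminal alkyne carbon is removed (through 23, 22 and 21) to give the aldehyde 20. An aldehyde on Cc allows the Cc aryl group to be introduced by enamine chemistry. The price is that 20 is an epimerisable α-aryl aldehyde, so the forward homologation must stay non-basic until the carbonyl group is gone.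

**20 to 16 + 19 (Cc–aryl bond).** The bond from Cc to its aryl group is cut, giving the 3,3-diarylpropanal 16 and the aryl donor 19 (from 17 and 18). This is preferred over cutting Ca–Cc because a catalyst can then set Cc independently of the neighbouring centre.

**16 to 13 + 15, and 13 to 10 + 11 (Ca).** The Ca–ring E bond is cut to the enal 13 and the ring E boron reagent 15 (from 14). Ca carries two aryl groups and no heteroatom, so a catalyst-controlled conjugate arylation is the most direct way to set it. The C4–Ca bond of 13 is then cut to the aryl bromide 10 and the three-carbon alkenyl boronate 11.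

**10 to 8 (dihydrofuran).** The C2–C3 bond is cut, leading to the aryl diazoacetate 8; the forward reaction is a catalyst-controlled carbene insertion into the benzylic ether C–H bond. It is done on this simple substrate, before the side chain exists, so that no other C–H bond, alkene or alkyne competes. C2 is set by the catalyst; C3 is then equilibrated to trans (through 9).

**8 to 6 to 4 to 3 to 1 + 2, with 5 (ring A).** The diazo ester 8 comes from the α-keto ester 6 (through 7). The benzyl ether of 6 is cut to phenol 4 and chloride 5. Phenol 4 comes from the dimethyl ether 3, whose ketone both carries the future C3 and directs cleavage of only the neighbouring methoxy group; this distinguishes the two ring A oxygens. Compound 3 is cut at the aryl–carbonyl bond to the symmetrical arene 1 and the acyl chloride 2.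

## Alternatives that were turned down

**Alternative 1: oxidative phenol–stilbene cyclisation.** The C3–C3a and C2–O bonds are cut together, leading back to an open trans-stilbene phenol whose ring A is a free resorcinol. In the forward step a one-electron oxidant (Ag2O, or FeCl3·6H2O at high dilution) makes a phenoxyl radical delocalised onto the stilbene carbon that becomes C3. This carbon bonds to ring A ortho to a hydroxyl, and the resulting quinone methide at C2 is trapped by that hydroxyl to give A1.
- For: it follows the likely biogenesis, closes two rings and sets C2 and C3 in one operation, and leaves only ether cleavage afterwards.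
- Against: the radical must attack a closed-shell resorcinol carbon in a seven-membered closure, while phenoxyl radicals readily dimerise through several C–C and C–O modes, so chemoselectivity rests on dilution alone. The face on which C3 bonds, relative to Ca and Cc, is controlled by no reagent. The substrate already needs the Ca/Cc pair and a differentiated pattern of free and methylated phenols.
- Comparison: it is stronger on step economy and mildness. The chosen route offers instead a ring closure whose constitution is fixed by connectivity and that makes no stereocentre.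

**Alternative 2: aryne insertion with ring expansion.** The C3–B1 and Cc–B6 bonds are cut, leading back to an aryne and a five-membered cyclic β-keto ester. In the forward step CsF releases the aryne from a silyl triflate; the enolate carbon adds at the aryne carbon remote from methoxy, the aryl anion closes onto the ketone, and the four-membered alkoxide fragments to the seven-membered keto ester A2.
- For: this is an established reaction class, run under mild fluoride conditions; it is convergent, and the methoxy group directs the regiochemistry.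
- Against: A2 is racemic. C3 and Ca are enolisable, Cc is still a ketone and C2 does not yet exist. Afterwards the route needs aryl addition and stereoselective removal of a tertiary hydroxyl at Cc, construction of the dihydrofuran from the ester, conversion of bromide into aldehyde, and a resolution or late asymmetric step, all on a flexible seven-membered ring.
- Comparison: its key step is probably more dependable than a high-temperature cycloaddition. The chosen route reaches its key step with all four centres fixed and needs only two steps after it.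

**Alternative 3: diaryl carbene C–H insertion to close the dihydrofuran last.** The C3–C2 bond is cut, leading back to a hydrazone at C3 of the preformed seven-membered ring and a 4-methoxybenzyl ether on the ring A oxygen. In the forward step MnO2 gives the diazo compound and Rh2(S-PTAD)4 (or its enantiomer) the diaryl carbene, which inserts into the benzylic ether C–H bond to give A3.
- For: this insertion type runs at low temperature with high stereocontrol in simple systems, sets two centres late, and A3 is close to the target.
- Against: the carbene carbon lies inside the dibenzo-fused seven-membered ring next to Ca and Cc, so the configuration at C3 depends on ring conformation and on catalyst matching. C3 cannot be corrected afterwards because it is not epimerisable. The seven-membered ketone with Ca and Cc in place must still be made by a separate ring construction, and the hydrazone is hindered.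
- Comparison: it is stronger in the mildness of its key step. The chosen route uses the same kind of insertion early, on a simple substrate where C3 can be equilibrated, and keeps its key step for a process that creates no stereocentre.

Key step: step 17

Assumption: the antipodes named for the three chiral catalysts (steps 5, 8 and 10) are those expected to give the drawn configurations; if the sense of induction proves opposite for any of them, its mirror-image form is used and nothing else changes.

## Route

Step 1
Reactants: 1 1-bromo-3,5-dimethoxybenzene; 2 methyl chlorooxoacetate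
Product: 3 methyl 2-(2-bromo-4,6-dimethoxyphenyl)-2-oxoacetate
Conditions: TiCl4, CH2Cl2, −20 to 0 °C
Reagents that add atoms: none
Why: Friedel–Crafts acylation; the carbon between bromine and methoxy is para to one methoxy group and ortho to the other, and is less crowded than the carbon between the two methoxy groups, so acylation there should dominate and any minor isomer is removed here.

Step 2
Reactants: 3 methyl 2-(2-bromo-4,6-dimethoxyphenyl)-2-oxoacetate
Product: 4 methyl 2-(2-bromo-6-hydroxy-4-methoxyphenyl)-2-oxoacetate
Conditions: BCl3, CH2Cl2, −78 to 0 °C; aqueous work-up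
Reagents that add atoms: none
Why: Chelation-controlled Lewis-acid ether cleavage: boron bound between the aryl ketone and the ortho methoxy oxygen delivers chloride only to that methyl group, so the para methoxy group and the ester remain and the two ring A oxygens become different.

Step 3
Reactants: 4 methyl 2-(2-bromo-6-hydroxy-4-methoxyphenyl)-2-oxoacetate; 5 4-methoxybenzyl chloride
Product: 6 methyl 2-{2-bromo-4-methoxy-6-[(4-methoxybenzyl)oxy]phenyl}-2-oxoacetate
Conditions: K2CO3, NaI (cat.), DMF, 50 °C
Reagents that add atoms: none
Why: Williamson ether synthesis with a reactive benzylic chloride; it installs the O–CH2–aryl unit whose CH2 becomes C2 and whose aryl group becomes the C2 aryl group.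

Step 4
Reactants: 6 methyl 2-{2-bromo-4-methoxy-6-[(4-methoxybenzyl)oxy]phenyl}-2-oxoacetate
Product: 8 methyl 2-{2-bromo-4-methoxy-6-[(4-methoxybenzyl)oxy]phenyl}-2-diazoacetate, via tosylhydrazone 7 (not isolated)
Conditions: TsNHNH2, toluene, 80 °C; then DBU, CH2Cl2, rt
Reagents that add atoms: 4-methylbenzenesulfonohydrazide, Cc1ccc(S(=O)(=O)NN)cc1
Why: Condensation of the reactive α-keto ester with the hydrazide, then base-induced loss of sulfinate (Bamford–Stevens reaction) gives the aryl diazoacetate directly at the correct oxidation level.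

Step 5
Reactants: 8 methyl 2-{2-bromo-4-methoxy-6-[(4-methoxybenzyl)oxy]phenyl}-2-diazoacetate
Product: 10 methyl (2S,3S)-4-bromo-6-methoxy-2-(4-methoxyphenyl)-2,3-dihydro-1-benzofuran-3-carboxylate (trans), via cis ester 9 (not isolated)
Conditions: Rh2(R-PTTL)4 (1 mol%; PTTL = N-phthaloyl-tert-leucinate), toluene, −60 °C; then NaOMe, MeOH, rt
Reagents that add atoms: none
Why: Intramolecular 1,5 C–H insertion of the dirhodium-bound donor/acceptor carbene into the ether CH2, which is activated by oxygen and by the 4-methoxyphenyl ring; the chiral carboxylate ligands select one of the two enantiotopic hydrogens and so set C2 (S), giving the kinetic cis ester. Methoxide then equilibrates the enolisable C3 to the more stable trans (3S) ester without touching C2.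

Step 6
Reactants: 10 methyl (2S,3S)-4-bromo-6-methoxy-2-(4-methoxyphenyl)-2,3-dihydro-1-benzofuran-3-carboxylate; 11 (E)-2-(3,3-diethoxyprop-1-en-1-yl)-4,4,5,5-tetramethyl-1,3,2-dioxaborolane
Product: 13 methyl (2S,3S)-6-methoxy-2-(4-methoxyphenyl)-4-[(E)-3-oxoprop-1-en-1-yl]-2,3-dihydro-1-benzofuran-3-carboxylate, via diethyl acetal 12 (not isolated)
Conditions: Pd(OAc)2, SPhos, K3PO4, toluene/H2O, 80 °C; then 1 M HCl, THF, rt
Reagents that add atoms: water, O
Why: Suzuki–Miyaura coupling at the hindered bromide with an electron-rich biaryl phosphine; the alkenyl group transfers with retention, and mild acid then hydrolyses the diethyl acetal to the E enal.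

Step 7
Reactants: 14 (5-formyl-2-methoxyphenyl)boronic acid
Product: 15 2-[3-(1,3,2-dioxaborolan-2-yl)-4-methoxyphenyl]-1,3-dioxolane
Conditions: ethane-1,2-diol, PPTS (cat.), toluene, reflux (Dean–Stark)
Reagents that add atoms: ethane-1,2-diol, OCCO
Why: Acid-catalysed acetalisation with azeotropic removal of water protects the aldehyde; the boronic acid is esterified by the diol at the same time, which is harmless because that B–O ester is hydrolysed in the aqueous medium of step 8.

Step 8
Reactants: 13 methyl (2S,3S)-6-methoxy-2-(4-methoxyphenyl)-4-[(E)-3-oxoprop-1-en-1-yl]-2,3-dihydro-1-benzofuran-3-carboxylate; 15 2-[3-(1,3,2-dioxaborolan-2-yl)-4-methoxyphenyl]-1,3-dioxolane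
Product: 16 methyl (2S,3S)-4-{(1R)-1-[5-(1,3-dioxolan-2-yl)-2-methoxyphenyl]-3-oxopropyl}-6-methoxy-2-(4-methoxyphenyl)-2,3-dihydro-1-benzofuran-3-carboxylate
Conditions: [RhCl(C2H4)2]2 (cat.), (R,R)-2,5-diphenylbicyclo[2.2.2]octa-2,5-diene (cat.), aq. KOH (substoichiometric), dioxane, 40 °C
Reagents that add atoms: none
Why: Hayashi–Miyaura conjugate arylation: the aryl–rhodium species formed by transmetalation adds to the β-carbon of the E enal, and the chiral diene ligand chooses the enal face and sets Ca (R) independently of the remote C2 and C3. Diene ligands are used because they favour 1,4- over 1,2-addition with enals.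

Step 9
Reactants: 17 anisole; 18 2-(diacetoxyiodo)-1,3,5-trimethylbenzene
Product: 19 (4-methoxyphenyl)(2,4,6-trimethylphenyl)iodonium trifluoromethanesulfonate
Conditions: TfOH, CH2Cl2, 0 °C to rt
Reagents that add atoms: trifluoromethanesulfonic acid, OS(=O)(=O)C(F)(F)F
Why: Electrophilic aromatic substitution of anisole at its para position by the acid-activated trivalent iodine reagent gives the unsymmetrical diaryliodonium salt; the mesityl group serves as the non-transferred aryl group.

Step 10
Reactants: 16 methyl (2S,3S)-4-{(1R)-1-[5-(1,3-dioxolan-2-yl)-2-methoxyphenyl]-3-oxopropyl}-6-methoxy-2-(4-methoxyphenyl)-2,3-dihydro-1-benzofuran-3-carboxylate; 19 (4-methoxyphenyl)(2,4,6-trimethylphenyl)iodonium trifluoromethanesulfonate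
Product: 20 methyl (2S,3S)-4-{(1R,2S)-1-[5-(1,3-dioxolan-2-yl)-2-methoxyphenyl]-2-(4-methoxyphenyl)-3-oxopropyl}-6-methoxy-2-(4-methoxyphenyl)-2,3-dihydro-1-benzofuran-3-carboxylate
Conditions: CuBr (10 mol%), (2R,5R)-5-benzyl-2-tert-butyl-3-methylimidazolidin-4-one·TCA (10 mol%), NaHCO3, toluene/Et2O, 23 °C; crude product used at once
Reagents that add atoms: none
Why: Enantioselective α-arylation of an aldehyde by combined enamine and copper catalysis: the iodonium salt transfers its 4-methoxyphenyl group to copper, and the chiral enamine attacks this aryl–copper species on the face left open by the imidazolidinone, so Cc (S) is set by the catalyst and not by Ca. The conditions are nearly neutral and the hindered product does not readily re-form an enamine, so the new centre should not epimerise.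

Step 11
Reactants: 20 methyl (2S,3S)-4-{(1R,2S)-1-[5-(1,3-dioxolan-2-yl)-2-methoxyphenyl]-2-(4-methoxyphenyl)-3-oxopropyl}-6-methoxy-2-(4-methoxyphenyl)-2,3-dihydro-1-benzofuran-3-carboxylate
Product: 21 methyl (2S,3S)-4-{(1R,2R)-4,4-dibromo-1-[5-(1,3-dioxolan-2-yl)-2-methoxyphenyl]-2-(4-methoxyphenyl)but-3-en-1-yl}-6-methoxy-2-(4-methoxyphenyl)-2,3-dihydro-1-benzofuran-3-carboxylate
Conditions: CBr4, PPh3, Et3N, CH2Cl2, 0 °C
Reagents that add atoms: carbon tetrabromide, BrC(Br)(Br)Br
Why: Ramirez dibromo-olefination (first stage of the Corey–Fuchs sequence) with a stabilised, non-basic ylide, chosen because it does not enolise the α-aryl aldehyde, so Cc is kept (its descriptor changes only through priorities). Et3N buffers acid and protects the acetal.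

Step 12
Reactants: 21 methyl (2S,3S)-4-{(1R,2R)-4,4-dibromo-1-[5-(1,3-dioxolan-2-yl)-2-methoxyphenyl]-2-(4-methoxyphenyl)but-3-en-1-yl}-6-methoxy-2-(4-methoxyphenyl)-2,3-dihydro-1-benzofuran-3-carboxylate
Product: 22 methyl (2S,3S)-4-{(1R,2R,3Z)-4-bromo-1-[5-(1,3-dioxolan-2-yl)-2-methoxyphenyl]-2-(4-methoxyphenyl)but-3-en-1-yl}-6-methoxy-2-(4-methoxyphenyl)-2,3-dihydro-1-benzofuran-3-carboxylate
Conditions: Bu3SnH, Pd(PPh3)4 (cat.), toluene, rt
Reagents that add atoms: none
Why: Palladium-catalysed hydrogenolysis of a gem-dibromoalkene: oxidative addition occurs selectively at the C–Br bond trans to the carbon substituent, giving the Z bromoalkene under neutral conditions that leave the ester and all stereocentres alone.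

Step 13
Reactants: 22 methyl (2S,3S)-4-{(1R,2R,3Z)-4-bromo-1-[5-(1,3-dioxolan-2-yl)-2-methoxyphenyl]-2-(4-methoxyphenyl)but-3-en-1-yl}-6-methoxy-2-(4-methoxyphenyl)-2,3-dihydro-1-benzofuran-3-carboxylate
Product: 24 (2S,3S)-4-{(1R,2R)-1-[5-(1,3-dioxolan-2-yl)-2-methoxyphenyl]-2-(4-methoxyphenyl)but-3-yn-1-yl}-6-methoxy-2-(4-methoxyphenyl)-2,3-dihydro-1-benzofuran-3-carboxylic acid, via alkyne ester 23 (not isolated)
Conditions: TBAF·3H2O, DMF, 60 °C; then LiOH, THF/H2O, 40 °C; AcOH to pH 5
Reagents that add atoms: lithium hydroxide, [Li+].[OH-]
Why: In the Z bromoalkene H and Br are anti, so wet fluoride brings about E2 elimination to the terminal alkyne without a strong base; saponification then frees the acid. C3 stays trans because that is its thermodynamic configuration, and the mild acidification spares the acetal.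

Step 14
Reactants: 24 (2S,3S)-4-{(1R,2R)-1-[5-(1,3-dioxolan-2-yl)-2-methoxyphenyl]-2-(4-methoxyphenyl)but-3-yn-1-yl}-6-methoxy-2-(4-methoxyphenyl)-2,3-dihydro-1-benzofuran-3-carboxylic acid; 25 1-methoxy-1,3-bis(trimethylsilyloxy)buta-1,3-diene
Product: 28 6-{(2S,3S)-4-[(1R,2R)-1-[5-(1,3-dioxolan-2-yl)-2-methoxyphenyl]-2-(4-methoxyphenyl)but-3-yn-1-yl]-6-methoxy-2-(4-methoxyphenyl)-2,3-dihydro-1-benzofuran-3-yl}-4-hydroxy-2H-pyran-2-one, via acid chloride 26 (not isolated), via diketo ester 27 (not isolated)
Conditions: 1-chloro-N,N,2-trimethylprop-1-en-1-amine, CH2Cl2, 0 °C; then 25, CH2Cl2, −78 °C to rt, aq. NH4Cl; then DBU, toluene, rt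
Reagents that add atoms: none
Why: The acid chloride is made under neutral conditions and acylates the bis-silyl dienolate of methyl acetoacetate at its terminal carbon (Mukaiyama-type Claisen condensation), which avoids a basic enolate that would deprotonate C3. DBU then closes the enol onto the ester to give the 4-hydroxy-2-pyrone.

Step 15
Reactants: 28 the 4-hydroxy-2-pyrone of step 14
Product: 29 6-{(2S,3S)-4-[(1R,2R)-1-[5-(1,3-dioxolan-2-yl)-2-methoxyphenyl]-2-(4-methoxyphenyl)but-3-yn-1-yl]-6-methoxy-2-(4-methoxyphenyl)-2,3-dihydro-1-benzofuran-3-yl}-4-methoxy-2H-pyran-2-one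
Conditions: Me2SO4, K2CO3, acetone, reflux
Reagents that add atoms: dimethyl sulfate, COS(=O)(=O)OC
Why: O-Alkylation of the vinylogous acid; with dimethyl sulfate and carbonate the 4-oxygen is methylated in preference, giving the 4-methoxy-2-pyrone whose methoxy group becomes the B3 oxygen.

Step 16
Reactants: 29 the 4-methoxy-2-pyrone terminal alkyne of step 15
Product: 30 the alkynyl pinacol boronate of 29 (all four stereocentres as in 29; the terminal alkyne carbon now bears the 4,4,5,5-tetramethyl-1,3,2-dioxaborolan-2-yl group)
Conditions: HBpin, Fe(OTf)2 (cat.), DABCO (cat.), toluene, 80 °C; filtration through Celite, used directly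
Reagents that add atoms: pinacolborane, CC1(C)OBOC1(C)C
Why: Catalytic dehydrogenative C–H borylation of a terminal alkyne: the acetylide formed on the metal exchanges with the B–H bond and H2 is released. No strong base is used, so the pyrone and the acidic C3–H are not attacked.

Step 17
Reactants: 30 the alkynyl pinacol boronate
Product: 32 penta-O-methyl vitisinol B ethylene acetal bearing a pinacol boronate on B5, via bridged lactone 31 (not isolated)
Conditions: 1,2-dichlorobenzene (degassed, dilute), BHT (cat.), 180 °C, sealed tube
Reagents that add atoms: none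
Why: On heating, the alkynyl boronate adds across positions 3 and 6 of the 4-methoxy-2-pyrone in a concerted intramolecular [4+2] cycloaddition to give the bridged lactone 31, which loses CO2 in an irreversible retro-[4+2] step and delivers aromatic ring B. The closest known reaction type is the Diels–Alder reaction of 2-pyrones with alkynes, including alkynyl boronates, followed by CO2 extrusion, which is also established with tethered alkynes. Ring B is closed by the two new σ bonds B1–B6 and B4–B5 and becomes aromatic on decarboxylation; the seven-membered ring is closed by the B1–B6 bond as the ring containing the five tether atoms C3, C3a, C4, Ca and Cc, the tether being attached at the diene terminus. No stereocentre survives the step: the two bridgehead centres of 31 are destroyed on aromatisation, so either face of the pyrone may react, and the four resident centres are untouched under neutral, aprotic conditions. The selectivity needed is regiochemical and is secured by connectivity, since the tether can only join pyrone carbon 6 to the alkyne carbon on Cc, which places methoxy on B3 and boron on B5. Moderate dilution favours the intramolecular reaction over pyrone dimerisation, and the ortho-disubstituted ring A limits the conformations of the tether and so lowers the entropic cost of the seven-membered closure.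

Step 18
Reactants: 32 the aryl pinacol boronate
Product: 34 penta-O-methyl vitisinol B (free B5 phenol and free aldehyde), via phenol acetal 33 (not isolated)
Conditions: 30% H2O2, aq. NaOH, THF, 0 °C; then 1 M HCl, THF, rt
Reagents that add atoms: hydrogen peroxide, OO; water, O
Why: Oxidation of the aryl C–B bond (aryl migration from boron to oxygen in the hydroperoxide adduct) gives the B5 phenol while the aldehyde is still an acetal, so no Dakin oxidation can occur. Dilute acid then hydrolyses the dioxolane.

Step 19
Reactants: 34 penta-O-methyl vitisinol B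
Product: 35 vitisinol B
Conditions: BBr3, CH2Cl2, −78 °C to rt; then H2O
Reagents that add atoms: none
Why: Lewis-acid cleavage of the five aryl methyl ethers (bromide attacks the methyl group of each boron-complexed ether). The low starting temperature limits ionisation of the benzylic C2–O bond, and aqueous work-up hydrolyses the aryl borates and any aldehyde–boron adduct.

## Compound list

1 | 1-bromo-3,5-dimethoxybenzene | COc1cc(Br)cc(OC)c1 | starting material
2 | methyl chlorooxoacetate | COC(=O)C(=O)Cl | starting material
3 | methyl 2-(2-bromo-4,6-dimethoxyphenyl)-2-oxoacetate | COC(=O)C(=O)c1c(Br)cc(OC)cc1OC | intermediate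
4 | methyl 2-(2-bromo-6-hydroxy-4-methoxyphenyl)-2-oxoacetate | COC(=O)C(=O)c1c(Br)cc(OC)cc1O | intermediate
5 | 4-methoxybenzyl chloride | COc1ccc(CCl)cc1 | starting material
6 | methyl 2-{2-bromo-4-methoxy-6-[(4-methoxybenzyl)oxy]phenyl}-2-oxoacetate | COC(=O)C(=O)c1c(Br)cc(OC)cc1OCc1ccc(OC)cc1 | intermediate
7 | N-tosylhydrazone of 6 | COC(=O)C(=NNS(=O)(=O)c1ccc(C)cc1)c1c(Br)cc(OC)cc1OCc1ccc(OC)cc1 | intermediate
8 | methyl 2-{2-bromo-4-methoxy-6-[(4-methoxybenzyl)oxy]phenyl}-2-diazoacetate | COC(=O)C(=[N+]=[N-])c1c(Br)cc(OC)cc1OCc1ccc(OC)cc1 | intermediate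
9 | methyl (2S,3R)-4-bromo-6-methoxy-2-(4-methoxyphenyl)-2,3-dihydro-1-benzofuran-3-carboxylate (cis) | Brc1cc(OC)cc2O[C@H](c3ccc(OC)cc3)[C@H](C(=O)OC)c12 | intermediate
10 | methyl (2S,3S)-4-bromo-6-methoxy-2-(4-methoxyphenyl)-2,3-dihydro-1-benzofuran-3-carboxylate (trans) | Brc1cc(OC)cc2O[C@H](c3ccc(OC)cc3)[C@@H](C(=O)OC)c12 | intermediate
11 | (E)-2-(3,3-diethoxyprop-1-en-1-yl)-4,4,5,5-tetramethyl-1,3,2-dioxaborolane | CCOC(OCC)/C=C/B1OC(C)(C)C(C)(C)O1 | starting material
12 | methyl (2S,3S)-4-[(E)-3,3-diethoxyprop-1-en-1-yl]-6-methoxy-2-(4-methoxyphenyl)-2,3-dihydro-1-benzofuran-3-carboxylate | CCOC(OCC)/C=C/c1cc(OC)cc2O[C@H](c3ccc(OC)cc3)[C@@H](C(=O)OC)c12 | intermediate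
13 | methyl (2S,3S)-6-methoxy-2-(4-methoxyphenyl)-4-[(E)-3-oxoprop-1-en-1-yl]-2,3-dihydro-1-benzofuran-3-carboxylate | O=C/C=C/c1cc(OC)cc2O[C@H](c3ccc(OC)cc3)[C@@H](C(=O)OC)c12 | intermediate
14 | (5-formyl-2-methoxyphenyl)boronic acid | COc1ccc(C=O)cc1B(O)O | starting material
15 | 2-[3-(1,3,2-dioxaborolan-2-yl)-4-methoxyphenyl]-1,3-dioxolane | COc1ccc(C2OCCO2)cc1B1OCCO1 | intermediate
16 | methyl (2S,3S)-4-{(1R)-1-[5-(1,3-dioxolan-2-yl)-2-methoxyphenyl]-3-oxopropyl}-6-methoxy-2-(4-methoxyphenyl)-2,3-dihydro-1-benzofuran-3-carboxylate | O=CC[C@@H](c1cc(C2OCCO2)ccc1OC)c1cc(OC)cc2O[C@H](c3ccc(OC)cc3)[C@@H](C(=O)OC)c12 | intermediate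
17 | anisole | COc1ccccc1 | starting material
18 | 2-(diacetoxyiodo)-1,3,5-trimethylbenzene | CC(=O)OI(OC(C)=O)c1c(C)cc(C)cc1C | starting material
19 | (4-methoxyphenyl)(2,4,6-trimethylphenyl)iodonium trifluoromethanesulfonate | COc1ccc([I+]c2c(C)cc(C)cc2C)cc1.[O-]S(=O)(=O)C(F)(F)F | intermediate
20 | methyl (2S,3S)-4-{(1R,2S)-1-[5-(1,3-dioxolan-2-yl)-2-methoxyphenyl]-2-(4-methoxyphenyl)-3-oxopropyl}-6-methoxy-2-(4-methoxyphenyl)-2,3-dihydro-1-benzofuran-3-carboxylate | O=C[C@H](c1ccc(OC)cc1)[C@@H](c1cc(C2OCCO2)ccc1OC)c1cc(OC)cc2O[C@H](c3ccc(OC)cc3)[C@@H](C(=O)OC)c12 | intermediate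
21 | methyl (2S,3S)-4-{(1R,2R)-4,4-dibromo-1-[5-(1,3-dioxolan-2-yl)-2-methoxyphenyl]-2-(4-methoxyphenyl)but-3-en-1-yl}-6-methoxy-2-(4-methoxyphenyl)-2,3-dihydro-1-benzofuran-3-carboxylate | BrC(Br)=C[C@H](c1ccc(OC)cc1)[C@@H](c1cc(C2OCCO2)ccc1OC)c1cc(OC)cc2O[C@H](c3ccc(OC)cc3)[C@@H](C(=O)OC)c12 | intermediate
22 | methyl (2S,3S)-4-{(1R,2R,3Z)-4-bromo-1-[5-(1,3-dioxolan-2-yl)-2-methoxyphenyl]-2-(4-methoxyphenyl)but-3-en-1-yl}-6-methoxy-2-(4-methoxyphenyl)-2,3-dihydro-1-benzofuran-3-carboxylate | Br/C=C\[C@H](c1ccc(OC)cc1)[C@@H](c1cc(C2OCCO2)ccc1OC)c1cc(OC)cc2O[C@H](c3ccc(OC)cc3)[C@@H](C(=O)OC)c12 | intermediate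
23 | methyl (2S,3S)-4-{(1R,2R)-1-[5-(1,3-dioxolan-2-yl)-2-methoxyphenyl]-2-(4-methoxyphenyl)but-3-yn-1-yl}-6-methoxy-2-(4-methoxyphenyl)-2,3-dihydro-1-benzofuran-3-carboxylate | C#C[C@H](c1ccc(OC)cc1)[C@@H](c1cc(C2OCCO2)ccc1OC)c1cc(OC)cc2O[C@H](c3ccc(OC)cc3)[C@@H](C(=O)OC)c12 | intermediate
24 | (2S,3S)-4-{(1R,2R)-1-[5-(1,3-dioxolan-2-yl)-2-methoxyphenyl]-2-(4-methoxyphenyl)but-3-yn-1-yl}-6-methoxy-2-(4-methoxyphenyl)-2,3-dihydro-1-benzofuran-3-carboxylic acid | C#C[C@H](c1ccc(OC)cc1)[C@@H](c1cc(C2OCCO2)ccc1OC)c1cc(OC)cc2O[C@H](c3ccc(OC)cc3)[C@@H](C(=O)O)c12 | intermediate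
25 | 1-methoxy-1,3-bis(trimethylsilyloxy)buta-1,3-diene | COC(O[Si](C)(C)C)=CC(=C)O[Si](C)(C)C | starting material
26 | acid chloride of 24 | C#C[C@H](c1ccc(OC)cc1)[C@@H](c1cc(C2OCCO2)ccc1OC)c1cc(OC)cc2O[C@H](c3ccc(OC)cc3)[C@@H](C(=O)Cl)c12 | intermediate
27 | methyl 3,5-dioxo-5-[the (2S,3S)-dihydrobenzofuran-3-yl group of 24]pentanoate | C#C[C@H](c1ccc(OC)cc1)[C@@H](c1cc(C2OCCO2)ccc1OC)c1cc(OC)cc2O[C@H](c3ccc(OC)cc3)[C@@H](C(=O)CC(=O)CC(=O)OC)c12 | intermediate
28 | 6-{(2S,3S)-4-[(1R,2R)-1-[5-(1,3-dioxolan-2-yl)-2-methoxyphenyl]-2-(4-methoxyphenyl)but-3-yn-1-yl]-6-methoxy-2-(4-methoxyphenyl)-2,3-dihydro-1-benzofuran-3-yl}-4-hydroxy-2H-pyran-2-one | C#C[C@H](c1ccc(OC)cc1)[C@@H](c1cc(C2OCCO2)ccc1OC)c1cc(OC)cc2O[C@H](c3ccc(OC)cc3)[C@@H](C3=CC(O)=CC(=O)O3)c12 | intermediate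
29 | 6-{(2S,3S)-4-[(1R,2R)-1-[5-(1,3-dioxolan-2-yl)-2-methoxyphenyl]-2-(4-methoxyphenyl)but-3-yn-1-yl]-6-methoxy-2-(4-methoxyphenyl)-2,3-dihydro-1-benzofuran-3-yl}-4-methoxy-2H-pyran-2-one | C#C[C@H](c1ccc(OC)cc1)[C@@H](c1cc(C2OCCO2)ccc1OC)c1cc(OC)cc2O[C@H](c3ccc(OC)cc3)[C@@H](C3=CC(OC)=CC(=O)O3)c12 | intermediate
30 | alkynyl pinacol boronate of 29: trans-dihydrobenzofuran with the 4-methoxy-2-pyron-6-yl group on C3 and the Ca/Cc side chain ending in C≡C–B(pinacolato) | C1COC(O1)c1ccc(OC)c(c1)[C@@H](c1cc(OC)cc2O[C@H](c3ccc(OC)cc3)[C@@H](C3=CC(OC)=CC(=O)O3)c12)[C@@H](c1ccc(OC)cc1)C#CB1OC(C)(C)C(C)(C)O1 | intermediate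
31 | bridged bicyclic lactone from addition of the alkyne across pyrone positions 3 and 6 of 30 (2-oxabicyclo[2.2.2]octa-5,7-dien-3-one core; bridgehead configurations not defined) | C1COC(O1)c1ccc(OC)c([C@H]2c3cc(OC)cc4c3[C@H](C56OC(=O)C(C(OC)=C5)C(B7OC(C)(C)C(C)(C)O7)=C6[C@@H]2c2ccc(OC)cc2)[C@@H](c2ccc(OC)cc2)O4)c1 | intermediate
32 | penta-O-methyl vitisinol B ethylene acetal with a pinacol boronate in place of the B5 hydroxyl | C1COC(O1)c1ccc(OC)c([C@H]2c3cc(OC)cc4c3[C@H](c3cc(OC)cc(B5OC(C)(C)C(C)(C)O5)c3[C@@H]2c2ccc(OC)cc2)[C@@H](c2ccc(OC)cc2)O4)c1 | intermediate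
33 | penta-O-methyl vitisinol B ethylene acetal (free B5 phenol) | C1COC(O1)c1ccc(OC)c([C@H]2c3cc(OC)cc4c3[C@H](c3cc(OC)cc(O)c3[C@@H]2c2ccc(OC)cc2)[C@@H](c2ccc(OC)cc2)O4)c1 | intermediate
34 | penta-O-methyl vitisinol B (free B5 phenol; other five phenols as methyl ethers) | O=Cc1ccc(OC)c([C@H]2c3cc(OC)cc4c3[C@H](c3cc(OC)cc(O)c3[C@@H]2c2ccc(OC)cc2)[C@@H](c2ccc(OC)cc2)O4)c1 | intermediate
35 | vitisinol B | O=Cc1ccc(O)c([C@H]2c3cc(O)cc4c3[C@H](c3cc(O)cc(O)c3[C@@H]2c2ccc(O)cc2)[C@@H](c2ccc(O)cc2)O4)c1 | target

## Step count and least certain steps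

Total: 19 steps. Longest linear sequence: 17 steps (steps 1–6, 8 and 10–19, from 1); steps 7 and 9 prepare the coupling partners 15 and 19.

**Step 17 (key step).** The most likely failure is that cycloaddition is too slow: a linear alkyne has to be bent over the pyrone within a tether that contains the rigid ring A, so at the temperature needed protodeboronation of the alkynyl boronate or ionisation of the C2–O bond may win. The fallback sets out from 29 and replaces the alkyne dienophile by an alkene, which tolerates the seven-membered transition state better. Hydroboration of 29 with HBpin and catalytic Cp2Zr(H)Cl gives the (E)-alkenyl pinacol boronate F1. Heating effects the intramolecular Diels–Alder reaction to the bridged lactone F2, which as an alkene adduct keeps its CO2 bridge. Oxidation of the C–B bond with H2O2 in buffered THF gives the secondary alcohol F3, and Swern oxidation gives the ketone F4. Heating F4 expels CO2, and the resulting cyclohexadienone tautomerises to the phenol, so the route is rejoined at 33.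

**Step 10.** The enamine of a β,β-diaryl aldehyde is crowded, so slow arylation, a mismatched pairing of catalyst and Ca, and partial epimerisation of the product are the risks. The fallback sets out from 16 and gives up catalyst control: palladium-catalysed α-arylation with 4-bromoanisole (Pd(OAc)2, rac-BINAP, Cs2CO3, dioxane, 80 °C) under equilibrating conditions gives 20 together with its epimer at the new centre, the (1R,2R) aldehyde F5. The two are separated by chromatography, and F5 is returned to the equilibrium with DBU and recycled. The route is rejoined at 20.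

**Step 5.** The ortho bromine twists the aryl group out of conjugation with the carbene and crowds the catalyst pocket, so the risk is erosion of enantioselectivity, and carbene dimerisation or addition to the anisyl ring may compete with insertion. The fallback sets out from 8: Rh2(OAc)4 in CH2Cl2 followed by NaOMe/MeOH gives the racemic trans ester, that is 10 together with its enantiomer, the (2R,3R) ester F6. The two are separated by preparative chromatography on a chiral stationary phase, and the route is rejoined at 10.

**Step 16.** Hydroboration of the alkyne or reduction of the pyrone carbonyl by HBpin may compete with dehydrogenative borylation, and the alkynyl boronate may lose boron on handling. The fallback sets out from 29 and moves the borylation to after ring B is formed. NBS with catalytic AgNO3 in acetone gives the bromoalkyne F7. Heating F7 brings about the same intramolecular cycloaddition and decarboxylation, giving the B5 aryl bromide F8. Borylation of F8 with B2pin2, Pd(dppf)Cl2 and KOAc in dioxane gives 32, where the route is rejoined.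

**Step 19.** BBr3 may ionise the benzylic C2–O bond (ring opening, epimerisation, Friedel–Crafts oligomerisation on the electron-rich rings) and may form bromine adducts at the free aldehyde. The fallback sets out from 33, isolated before the acid treatment of step 18, and changes to nucleophilic demethylation with the aldehyde still masked. NaSEt in DMF at 140 °C cleaves the five methyl ethers by SN2 attack on methyl and gives the hexaphenol acetal F9. Dilute HCl in THF then releases the aldehyde, and the route is rejoined at 35.

## Further compounds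

F1 | step 17 | (E)-alkenyl pinacol boronate from hydroboration of 29 | C1COC(O1)c1ccc(OC)c(c1)[C@@H](c1cc(OC)cc2O[C@H](c3ccc(OC)cc3)[C@@H](C3=CC(OC)=CC(=O)O3)c12)[C@@H](c1ccc(OC)cc1)/C=C/B1OC(C)(C)C(C)(C)O1
F2 | step 17 | bridged lactone from intramolecular Diels–Alder reaction of F1 (2-oxabicyclo[2.2.2]oct-5-en-3-one core with the pinacol boronate on sp3 carbon; new centres not defined) | C1COC(O1)c1ccc(OC)c([C@H]2c3cc(OC)cc4c3[C@H](C56OC(=O)C(C(OC)=C5)C(B7OC(C)(C)C(C)(C)O7)C6[C@@H]2c2ccc(OC)cc2)[C@@H](c2ccc(OC)cc2)O4)c1
F3 | step 17 | secondary alcohol from C–B oxidation of F2 | C1COC(O1)c1ccc(OC)c([C@H]2c3cc(OC)cc4c3[C@H](C56OC(=O)C(C(OC)=C5)C(O)C6[C@@H]2c2ccc(OC)cc2)[C@@H](c2ccc(OC)cc2)O4)c1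
F4 | step 17 | ketone from oxidation of F3 | C1COC(O1)c1ccc(OC)c([C@H]2c3cc(OC)cc4c3[C@H](C56OC(=O)C(C(OC)=C5)C(=O)C6[C@@H]2c2ccc(OC)cc2)[C@@H](c2ccc(OC)cc2)O4)c1
F5 | step 10 | epimer of 20 at the aldehyde α-carbon, (1R,2R) side chain | O=C[C@@H](c1ccc(OC)cc1)[C@@H](c1cc(C2OCCO2)ccc1OC)c1cc(OC)cc2O[C@H](c3ccc(OC)cc3)[C@@H](C(=O)OC)c12
F6 | step 5 | methyl (2R,3R)-4-bromo-6-methoxy-2-(4-methoxyphenyl)-2,3-dihydro-1-benzofuran-3-carboxylate (enantiomer of 10) | Brc1cc(OC)cc2O[C@@H](c3ccc(OC)cc3)[C@H](C(=O)OC)c12
F7 | step 16 | 1-bromoalkyne from 29 | C1COC(O1)c1ccc(OC)c(c1)[C@@H](c1cc(OC)cc2O[C@H](c3ccc(OC)cc3)[C@@H](C3=CC(OC)=CC(=O)O3)c12)[C@@H](c1ccc(OC)cc1)C#CBr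
F8 | step 16 | penta-O-methyl vitisinol B ethylene acetal with bromine in place of the B5 hydroxyl | C1COC(O1)c1ccc(OC)c([C@H]2c3cc(OC)cc4c3[C@H](c3cc(OC)cc(Br)c3[C@@H]2c2ccc(OC)cc2)[C@@H](c2ccc(OC)cc2)O4)c1
F9 | step 19 | vitisinol B ethylene acetal (six free phenols) | C1COC(O1)c1ccc(O)c([C@H]2c3cc(O)cc4c3[C@H](c3cc(O)cc(O)c3[C@@H]2c2ccc(O)cc2)[C@@H](c2ccc(O)cc2)O4)c1
A1 | alternative 1 | tetra-O-methyl vitisinol B (free ring A hydroxyl and free 4-hydroxyphenyl on C2) | O=Cc1ccc(OC)c([C@H]2c3cc(O)cc4c3[C@H](c3cc(OC)cc(OC)c3[C@@H]2c2ccc(OC)cc2)[C@@H](c2ccc(O)cc2)O4)c1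
A2 | alternative 2 | racemic seven-membered keto ester with the ester on C3, the ketone at Cc and the bromo-methoxyphenyl ring on Ca | COC(=O)C1c2cc(OC)cc(OC)c2C(=O)C(c2cc(Br)ccc2OC)c2cc(OCOC)cc(OCOC)c21
A3 | alternative 3 | hexa-O-methyl vitisinol B with bromine in place of the formyl group | Brc1ccc(OC)c([C@H]2c3cc(OC)cc4c3[C@H](c3cc(OC)cc(OC)c3[C@@H]2c2ccc(OC)cc2)[C@@H](c2ccc(OC)cc2)O4)c1
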